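**Assumption:** the target has no stereocentre or other stereogenic element, so there is no enantiomer to select; it is made in the free hydrogen sulfate form drawn.

## Retrosynthetic overview

1. Target ⇐ hydrogenolysis of the 5,4'-di-O-benzyl ether of rhamnazin 3-O-sulfate, so the sulfate goes onto the only free hydroxyl and no regioselectivity problem arises.
2. 3-O-sulfate ⇐ O-sulfation of the 5,4'-di-O-benzyl flavonol with an SO3–amine complex.
3. Flavonol ⇐ Algar–Flynn–Oyamada oxidative cyclisation of a 2'-hydroxychalcone; this is the only ring-forming step and closes ring C.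
4. Chalcone ⇐ Claisen–Schmidt condensation of mono-O-benzylated 2',6'-dihydroxy-4'-methoxyacetophenone (ring A) with O-benzylvanillin (ring B).
5. Ring order: rings A and B are bought; ring C (the pyranone) is formed last, in step 3.

## Route

Step 1
Reactants: 1 2',6'-dihydroxy-4'-methoxyacetophenone
Product: 2 1-[2-(benzyloxy)-6-hydroxy-4-methoxyphenyl]ethan-1-one
Conditions: BnBr (1.05 equiv), K2CO3 (1.1 equiv), acetone, reflux, 6 h
Reagents that add atoms: benzyl bromide, BrCc1ccccc1
Why: Williamson O-alkylation: the two phenols of 1 are equivalent by symmetry, and once one is benzylated the other stays hydrogen-bonded to the ketone and is much less nucleophilic, so one equivalent of BnBr gives the mono-ether.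

Step 2
Reactants: 2 1-[2-(benzyloxy)-6-hydroxy-4-methoxyphenyl]ethan-1-one; 3 4-(benzyloxy)-3-methoxybenzaldehyde (O-benzylvanillin)
Product: 4 (E)-1-[2-(benzyloxy)-6-hydroxy-4-methoxyphenyl]-3-[4-(benzyloxy)-3-methoxyphenyl]prop-2-en-1-one
Conditions: KOH (50% aq), EtOH, rt, 36 h
Reagents that add atoms: none
Why: Claisen–Schmidt (crossed aldol) condensation: the methyl ketone enolate adds to the non-enolisable aldehyde and E1cB dehydration gives the conjugated (E)-enone under thermodynamic control.

Step 3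
Reactants: 4 (E)-1-[2-(benzyloxy)-6-hydroxy-4-methoxyphenyl]-3-[4-(benzyloxy)-3-methoxyphenyl]prop-2-en-1-one
Product: 6 5-(benzyloxy)-2-[4-(benzyloxy)-3-methoxyphenyl]-3-hydroxy-7-methoxy-4H-chromen-4-one, via trans-dihydroflavonol 5 (not isolated)
Conditions: 30% aq H2O2 (5 equiv), NaOH (2 M aq), MeOH–THF, 0 °C to rt, 16 h
Reagents that add atoms: hydrogen peroxide, OO
Why: Algar–Flynn–Oyamada reaction: the 2'-phenoxide closes ring C by conjugate addition while alkaline H2O2 oxygenates the α-carbon to give the racemic trans-dihydroflavonol 5, whose two transient stereocentres are erased when excess peroxide dehydrogenates it to the flavonol.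

Step 4
Reactants: 6 5-(benzyloxy)-2-[4-(benzyloxy)-3-methoxyphenyl]-3-hydroxy-7-methoxy-4H-chromen-4-one
Product: 7 5-(benzyloxy)-2-[4-(benzyloxy)-3-methoxyphenyl]-7-methoxy-4-oxo-4H-chromen-3-yl hydrogen sulfate (handled as its triethylammonium salt)
Conditions: SO3·NEt3 (6 equiv), N,N-dimethylacetamide, 65 °C, 6 h
Reagents that add atoms: sulfur trioxide–triethylamine complex, CC[N+](CC)(CC)S(=O)(=O)[O-]
Why: O-sulfation with a sulfur trioxide–amine complex: the enolic 3-OH is the only free hydroxyl in 6, so SO3 transfer is necessarily regioselective, and the monoester is obtained as an amine salt that never sees acid.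

Step 5
Reactants: 7 5-(benzyloxy)-2-[4-(benzyloxy)-3-methoxyphenyl]-7-methoxy-4-oxo-4H-chromen-3-yl hydrogen sulfate
Product: 8 rhamnazin 3-O-sulfate (5-hydroxy-2-(4-hydroxy-3-methoxyphenyl)-7-methoxy-4-oxo-4H-chromen-3-yl hydrogen sulfate)
Conditions: H2 (1 atm), 10% Pd/C, MeOH–THF, rt, 3 h; then strongly acidic cation-exchange resin (H+ form), 0 °C, freeze-drying
Reagents that add atoms: none
Why: Catalytic hydrogenolysis of the two benzyl aryl ethers: the sulfate monoester anion and the chromone C2=C3 bond are inert to H2 over Pd/C at 1 atm, so both phenols are unmasked without touching the sulfate, and no stereocentre is present or formed.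

## Compound list

1 | 2',6'-dihydroxy-4'-methoxyacetophenone | CC(=O)c1c(O)cc(OC)cc1O | starting material
2 | 1-[2-(benzyloxy)-6-hydroxy-4-methoxyphenyl]ethan-1-one | CC(=O)c1c(O)cc(OC)cc1OCc1ccccc1 | intermediate
3 | 4-(benzyloxy)-3-methoxybenzaldehyde | COc1cc(C=O)ccc1OCc1ccccc1 | starting material
4 | (E)-1-[2-(benzyloxy)-6-hydroxy-4-methoxyphenyl]-3-[4-(benzyloxy)-3-methoxyphenyl]prop-2-en-1-one | COc1cc(O)c(C(=O)/C=C/c2ccc(OCc3ccccc3)c(OC)c2)c(OCc2ccccc2)c1 | intermediate
5 | rac-(2R,3R)-5-(benzyloxy)-2-[4-(benzyloxy)-3-methoxyphenyl]-3-hydroxy-7-methoxychroman-4-one (trans-dihydroflavonol, racemic, one enantiomer drawn) | COc1cc(ccc1OCc1ccccc1)[C@@H]1[C@H](C(=O)c2c(OCc3ccccc3)cc(OC)cc2O1)O | intermediate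
6 | 5-(benzyloxy)-2-[4-(benzyloxy)-3-methoxyphenyl]-3-hydroxy-7-methoxy-4H-chromen-4-one | COc1cc(OCc2ccccc2)c2c(=O)c(O)c(-c3ccc(OCc4ccccc4)c(OC)c3)oc2c1 | intermediate
7 | 5-(benzyloxy)-2-[4-(benzyloxy)-3-methoxyphenyl]-7-methoxy-4-oxo-4H-chromen-3-yl hydrogen sulfate | COc1cc(OCc2ccccc2)c2c(=O)c(OS(=O)(=O)O)c(-c3ccc(OCc4ccccc4)c(OC)c3)oc2c1 | intermediate
8 | rhamnazin 3-O-sulfate | COc1cc(O)c2c(=O)c(OS(=O)(=O)O)c(-c3ccc(O)c(OC)c3)oc2c1 | target

## Step count and risk

Total step count: 5. Longest linear sequence: 5 steps (1 → 2 → 4 → 6 → 7 → 8).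

The three steps most likely to fail are steps 3, 4 and 5.

**Step 3.** The 6'-benzyloxy group of chalcone 4 can divert the Algar–Flynn–Oyamada reaction towards the aurone, so the flavonol yield may be low. The fallback sets out from 4 and comes back to the route at 6. Chalcone 4 is cyclised oxidatively with catalytic iodine in DMSO at 130 °C to the flavone 5-(benzyloxy)-2-[4-(benzyloxy)-3-methoxyphenyl]-7-methoxy-4H-chromen-4-one F1. The C2=C3 bond of F1 is then epoxidised with dimethyldioxirane in acetone/CH2Cl2 at 0 °C to the racemic cis-fused epoxide 5-(benzyloxy)-2-[4-(benzyloxy)-3-methoxyphenyl]-2,3-epoxy-7-methoxychroman-4-one F2. Catalytic p-TsOH opens F2 and it tautomerises to flavonol 6. This separates ring closure from C3 oxygenation, so no aurone can form.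

**Step 4.** Direct sulfation of the hindered, hydrogen-bonded 3-OH may be sluggish, and the ionic product is awkward to purify. The fallback sets out from 6 and comes back at 7. Flavonol 6 is treated with 2,2,2-trichloroethyl chlorosulfate, Et3N and DMAP in THF (0 °C to rt) to give the neutral, silica-stable 5-(benzyloxy)-2-[4-(benzyloxy)-3-methoxyphenyl]-7-methoxy-4-oxo-4H-chromen-3-yl 2,2,2-trichloroethyl sulfate F3. Zinc dust and ammonium formate in MeOH at rt then remove the trichloroethyl group by reductive β-elimination, leaving the benzyl ethers intact and giving 7.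

**Step 5.** Hydrogenolysis in the presence of the acid-labile 3-sulfate may cause partial desulfation, and the 5-O-benzyl group may cleave slowly. The fallback sets out from 6 and comes back at 8. Flavonol 6 is first debenzylated (H2, Pd/C, THF–MeOH) to rhamnazin F4. F4 is sulfated at both reactive hydroxyls with excess SO3·NEt3 in N,N-dimethylacetamide at 65 °C, the chelated 5-OH staying free, to give rhamnazin 3,4'-bis(hydrogen sulfate) F5. Aryl sulfatase from Helix pomatia (acetate buffer, pH 5, 37 °C) then hydrolyses only the phenolic 4'-sulfate; the enolic 3-sulfate is not a substrate, so the product is 8. Regiocontrol comes from the enzyme instead of from protecting groups.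

## Further compounds

F1 | step 3 | 5-(benzyloxy)-2-[4-(benzyloxy)-3-methoxyphenyl]-7-methoxy-4H-chromen-4-one | COc1cc(OCc2ccccc2)c2c(=O)cc(-c3ccc(OCc4ccccc4)c(OC)c3)oc2c1
F2 | step 3 | racemic cis-fused 5-(benzyloxy)-2-[4-(benzyloxy)-3-methoxyphenyl]-2,3-epoxy-7-methoxychroman-4-one (one enantiomer drawn) | COc1cc(OCc2ccccc2)c2C(=O)[C@@H]5O[C@]5(c3ccc(OCc4ccccc4)c(OC)c3)Oc2c1
F3 | step 4 | 5-(benzyloxy)-2-[4-(benzyloxy)-3-methoxyphenyl]-7-methoxy-4-oxo-4H-chromen-3-yl 2,2,2-trichloroethyl sulfate | COc1cc(OCc2ccccc2)c2c(=O)c(OS(=O)(=O)OCC(Cl)(Cl)Cl)c(-c3ccc(OCc4ccccc4)c(OC)c3)oc2c1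
F4 | step 5 | rhamnazin (3,5-dihydroxy-2-(4-hydroxy-3-methoxyphenyl)-7-methoxy-4H-chromen-4-one) | COc1cc(O)c2c(=O)c(O)c(-c3ccc(O)c(OC)c3)oc2c1
F5 | step 5 | rhamnazin 3,4'-bis(hydrogen sulfate) | COc1cc(O)c2c(=O)c(OS(=O)(=O)O)c(-c3ccc(OS(=O)(=O)O)c(OC)c3)oc2c1
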